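Assumption: andrographolide (bulk extract product of Andrographis paniculata) is taken as the cheap commercial starting material. The target is read as the ent-labdane (4R,5S,9R,10S,13Z) acid, which has the same C4, C5, C9 and C10 configuration as andrographolide; ent-labdane numbering is used throughout.

## Retrosynthetic overview

1. No ring is built: ring A, ring B and all four stereocentres come from andrographolide.
2. Last C–O disconnection: the C16–O acetyl ester, made on the hydroxide-opened 15,16-olide by a carboxylate-directed acetyl transfer.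
3. The 15,16-olide comes from the 16,15-olide (andrograpanin) by reduction to the Z-ene-diol and regioselective oxidative lactonisation at C15, which transposes the carbonyl.
4. Andrograpanin comes from andrographolide by SN2' hydride reduction (C14 deoxygenation with alkene shift) and radical C3 deoxygenation through the 3,19-cyclic thionocarbonate.

## Route

Step 1
Reactants: 1 andrographolide
Product: 3 14-O-acetyl-3,19-O-thiocarbonylandrographolide, via cyclic thionocarbonate 2 (not isolated)
Conditions: 1,1'-thiocarbonyldiimidazole (1.1 equiv), DMAP (0.1 equiv), THF/pyridine 4:1, 0 °C to rt, 6 h; then Ac2O (4 equiv), 0 °C to rt, 2 h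
Reagents that add atoms: 1,1'-thiocarbonyldiimidazole S=C(n1ccnc1)n1ccnc1; acetic anhydride CC(=O)OC(C)=O
Why: Thiocarbonyl transfer (acyl substitution) goes first to the primary C19 hydroxyl and closes on the syn C3 hydroxyl to a six-membered 1,3-dioxane-2-thione, the same cis-1,3-diol that forms the known 3,19-acetals; excess Ac2O then esterifies the remaining allylic C14 hydroxyl and scavenges the liberated imidazole, and no stereocentre is touched.

Step 2
Reactants: 3 14-O-acetyl-3,19-O-thiocarbonylandrographolide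
Product: 4 3,19-O-thiocarbonyl-14-deoxyandrographolide
Conditions: NaBH4 (1.0 equiv), THF/EtOH 10:1, −20 to 0 °C, 30 min; AcOH quench
Reagents that add atoms: none
Why: Conjugate hydride addition at C12 of the alpha-alkylidene-beta-acetoxy lactone followed by E1cB loss of acetate (SN2' reduction, as with Morita–Baylis–Hillman acetates) moves the double bond into the lactone ring and removes the C14 oxygen, erasing that stereocentre as planned.

Step 3
Reactants: 4 3,19-O-thiocarbonyl-14-deoxyandrographolide
Product: 6 andrograpanin (ent-19-hydroxylabda-8(17),13-dien-16,15-olide), via stannyl thiocarbonate 5 (not isolated)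
Conditions: Bu3SnH (2.0 equiv, slow addition), AIBN (0.2 equiv), toluene, 110 °C, 2 h; then KF (aq), MeOH, rt, 1 h
Reagents that add atoms: none
Why: Barton–McCombie deoxygenation of a cyclic thionocarbonate: the tin radical adds to sulfur and the adduct fragments toward the secondary C3 radical, not the primary neopentyl C19 radical, so C3 becomes CH2 while C19 keeps its oxygen, which is freed by fluoride cleavage of the Sn–S bond and loss of COS.

Step 4
Reactants: 6 andrograpanin
Product: 7 ent-labda-8(17),13Z-diene-15,16,19-triol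
Conditions: i-Bu2AlH (5 equiv), CH2Cl2, −78 to 0 °C, 2 h; aq. KNaC4H4O6 work-up
Reagents that add atoms: none
Why: Excess i-Bu2AlH reduces the butenolide carbonyl by 1,2-hydride addition to the allylic diol without conjugate reduction, and the Z geometry of C13=C14 is fixed by the ring it came from.

Step 5
Reactants: 7 ent-labda-8(17),13Z-diene-15,16,19-triol
Product: 9 ent-19-hydroxylabda-8(17),13-dien-15,16-olide, via lactol 8 (not isolated)
Conditions: activated MnO2 (25 equiv), CH2Cl2, rt, 16 h
Reagents that add atoms: none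
Why: Oxidative lactonisation with MnO2, which oxidises only allylic alcohols: the less hindered C15 carbinol is oxidised first, the enal is trapped by the C16 hydroxyl as lactol 8 and oxidised on to the lactone, so the carbonyl is transposed from C16 to C15 while the saturated C19 alcohol is untouched (the minor regioisomer is 6 itself and is recycled through step 4).

Step 6
Reactants: 9 ent-19-hydroxylabda-8(17),13-dien-15,16-olide
Product: 12 ent-16-acetoxy-19-hydroxylabda-8(17),13Z-dien-15-oic acid (target), via hydroxy carboxylate salt 10 (not isolated), via acetoxy carboxylate salt 11 (not isolated)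
Conditions: Bu4NOH (1.0 equiv, 1 M in MeOH), THF/H2O, 0 °C to rt, 1 h; evaporate, azeotrope with MeCN; N-acetylimidazole (1.5 equiv), 4 Å MS, MeCN, rt to 40 °C, 12 h; cold 0.5 M HCl to pH 3
Reagents that add atoms: tetrabutylammonium hydroxide CCCC[N+](CCCC)(CCCC)CCCC.[OH-]; N-acetylimidazole CC(=O)n1ccnc1
Why: Proposed new method: carboxylate-gated hydroxyl acetylation, in which the cis carboxylate of salt 10 hydrogen-bonds the C16 hydroxyl in a seven-membered chelate and acts as an intramolecular general base for its attack on N-acetylimidazole, an acyl donor whose imidazolide leaving group is too basic to be expelled after carboxylate attack, so no mixed anhydride and hence no relactonisation to 9 can arise, while the unassisted neopentyl C19 hydroxyl reacts far more slowly and the Z geometry is inherited from the ring of 9; the closest known reaction types are acetate-anion-catalysed, hydrogen-bond-directed regioselective acylation of diols and carboxylate general-base catalysis of N-acetylimidazole solvolysis.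

## Compound list

1 | andrographolide, (3R,4R,5S,9R,10S,12E,14S)-3,14,19-trihydroxy-ent-labda-8(17),12-dien-16,15-olide | C=C1CC[C@@H]2[C@](C)(CO)[C@H](O)CC[C@@]2(C)[C@@H]1C/C=C1/C(=O)OC[C@H]1O | starting material
2 | 3,19-O-thiocarbonylandrographolide (six-membered cyclic thionocarbonate over O3 and O19, C14 hydroxyl free; not isolated) | C=C1CC[C@@H]2[C@]3(C)COC(=S)O[C@@H]3CC[C@@]2(C)[C@@H]1C/C=C1/C(=O)OC[C@H]1O | intermediate
3 | 14-O-acetyl-3,19-O-thiocarbonylandrographolide | C=C1CC[C@@H]2[C@]3(C)COC(=S)O[C@@H]3CC[C@@]2(C)[C@@H]1C/C=C1/C(=O)OC[C@H]1OC(C)=O | intermediate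
4 | 3,19-O-thiocarbonyl-14-deoxyandrographolide (ent-labda-8(17),13-dien-16,15-olide-3,19-diyl thionocarbonate) | C=C1CC[C@@H]2[C@]3(C)COC(=S)O[C@@H]3CC[C@@]2(C)[C@@H]1CCC1=CCOC1=O | intermediate
5 | 19-O-[(tributylstannylsulfanyl)carbonyl]andrograpanin (not isolated) | C=C1CC[C@@H]2[C@](C)(COC(=O)S[Sn](CCCC)(CCCC)CCCC)CCC[C@@]2(C)[C@@H]1CCC1=CCOC1=O | intermediate
6 | andrograpanin, (4R,5S,9R,10S)-ent-19-hydroxylabda-8(17),13-dien-16,15-olide | C=C1CC[C@@H]2[C@](C)(CO)CCC[C@@]2(C)[C@@H]1CCC1=CCOC1=O | intermediate
7 | (4R,5S,9R,10S,13Z)-ent-labda-8(17),13-diene-15,16,19-triol | C=C1CC[C@@H]2[C@](C)(CO)CCC[C@@]2(C)[C@@H]1CC/C(CO)=C/CO | intermediate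
8 | ent-15,16-epoxylabda-8(17),13-diene-15,19-diol (lactol, mixture of C15 epimers; not isolated) | C=C1CC[C@@H]2[C@](C)(CO)CCC[C@@]2(C)[C@@H]1CCC1=CC(O)OC1 | intermediate
9 | (4R,5S,9R,10S)-ent-19-hydroxylabda-8(17),13-dien-15,16-olide | C=C1CC[C@@H]2[C@](C)(CO)CCC[C@@]2(C)[C@@H]1CCC1=CC(=O)OC1 | intermediate
10 | tetrabutylammonium (13Z)-ent-16,19-dihydroxylabda-8(17),13-dien-15-oate (not isolated) | C=C1CC[C@@H]2[C@](C)(CO)CCC[C@@]2(C)[C@@H]1CC/C(CO)=C/C(=O)[O-].CCCC[N+](CCCC)(CCCC)CCCC | intermediate
11 | tetrabutylammonium (13Z)-ent-16-acetoxy-19-hydroxylabda-8(17),13-dien-15-oate (not isolated) | C=C1CC[C@@H]2[C@](C)(CO)CCC[C@@]2(C)[C@@H]1CC/C(=C/C(=O)[O-])COC(C)=O.CCCC[N+](CCCC)(CCCC)CCCC | intermediate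
12 | (4R,5S,9R,10S,13Z)-ent-16-acetoxy-19-hydroxylabda-8(17),13-dien-15-oic acid | C=C1CC[C@@H]2[C@](C)(CO)CCC[C@@]2(C)[C@@H]1CC/C(=C/C(=O)O)COC(C)=O | target

## Step count and risk

Total step count: 6. Longest linear sequence: 6 steps, from 1 to 12.

The three steps most likely to fail:

Step 2. The thionocarbonate may not survive borohydride and ethoxide, and elimination of the C14 acetate to the 11,12-diene may outrun the SN2' hydride. The fallback carries the 1,3-diol as acetates through the hydride step and installs the thionocarbonate afterwards. It sets out from 1: Ac2O, pyridine and DMAP give 3,14,19-tri-O-acetylandrographolide F1; NaBH4 in THF/MeOH at 0 °C gives 3,19-di-O-acetyl-14-deoxyandrographolide F2; K2CO3 in MeOH gives 14-deoxyandrographolide F3; 1,1'-thiocarbonyldiimidazole with DMAP in THF then closes the 3,19-thionocarbonate, and the route is rejoined at 4.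

Step 5. The regioselectivity of the MnO2 lactonisation (C15 against C16 carbinol) may be modest. The fallback transposes the carbonyl through a furan instead of the diol. It sets out from 6: i-Bu2AlH (2.2 equiv, −78 °C) gives the C16 lactol ent-15,16-epoxylabda-8(17),13-diene-16,19-diol F4, which dehydrates on dilute H2SO4 work-up to the furan ent-15,16-epoxylabda-8(17),13(16),14-trien-19-ol F5. Photo-oxygenation (O2, light, tetraphenylporphyrin, i-Pr2NEt, CH2Cl2, −78 °C), in which the hindered base removes the bridgehead proton remote from the alkyl group, gives ent-16,19-dihydroxylabda-8(17),13-dien-15,16-olide F6. NaBH4 in EtOH at 0 °C reduces its open aldehyde form to sodium (13Z)-ent-16,19-dihydroxylabda-8(17),13-dien-15-oate F7, which lactonises on acidification with HCl, and the route is rejoined at 9.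

Step 6 (the proposed new method). Acyl transfer may be slow, some acid may relactonise to 9 (recoverable), or the C19 hydroxyl may be partly acetylated. The fallback uses known chemistry, puts the acetate on before the acid exists and makes the acid last by oxidation, as in the nerol to neral to nerolic acid sequence. It sets out from 7: TBDPSCl and imidazole in CH2Cl2 at −40 °C silylate the least hindered C15 hydroxyl to give (13Z)-ent-15-(tert-butyldiphenylsilyloxy)labda-8(17),13-diene-16,19-diol F8; AcCl and 2,4,6-collidine in CH2Cl2 at −78 °C acetylate the allylic C16 hydroxyl in preference to the neopentyl C19 hydroxyl to give (13Z)-ent-16-acetoxy-15-(tert-butyldiphenylsilyloxy)labda-8(17),13-dien-19-ol F9; HF·pyridine in THF at 0 °C gives (13Z)-ent-16-acetoxylabda-8(17),13-diene-15,19-diol F10; MnO2 in CH2Cl2 gives (13Z)-ent-16-acetoxy-19-hydroxylabda-8(17),13-dien-15-al F11; NaClO2, NaH2PO4 and 2-methyl-2-butene in t-BuOH/H2O then give the acid, and the route is rejoined at 12.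

Further compounds

F1 | step 2 | 3,14,19-tri-O-acetylandrographolide | C=C1CC[C@@H]2[C@](C)(COC(C)=O)[C@H](OC(C)=O)CC[C@@]2(C)[C@@H]1C/C=C1/C(=O)OC[C@H]1OC(C)=O
F2 | step 2 | 3,19-di-O-acetyl-14-deoxyandrographolide | C=C1CC[C@@H]2[C@](C)(COC(C)=O)[C@H](OC(C)=O)CC[C@@]2(C)[C@@H]1CCC1=CCOC1=O
F3 | step 2 | 14-deoxyandrographolide | C=C1CC[C@@H]2[C@](C)(CO)[C@H](O)CC[C@@]2(C)[C@@H]1CCC1=CCOC1=O
F4 | step 5 | ent-15,16-epoxylabda-8(17),13-diene-16,19-diol (C16 lactol, epimer mixture) | C=C1CC[C@@H]2[C@](C)(CO)CCC[C@@]2(C)[C@@H]1CCC1=CCOC1O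
F5 | step 5 | ent-15,16-epoxylabda-8(17),13(16),14-trien-19-ol (3-substituted furan) | C=C1CC[C@@H]2[C@](C)(CO)CCC[C@@]2(C)[C@@H]1CCc1ccoc1
F6 | step 5 | ent-16,19-dihydroxylabda-8(17),13-dien-15,16-olide (gamma-hydroxybutenolide, C16 epimer mixture) | C=C1CC[C@@H]2[C@](C)(CO)CCC[C@@]2(C)[C@@H]1CCC1=CC(=O)OC1O
F7 | step 5 | sodium (13Z)-ent-16,19-dihydroxylabda-8(17),13-dien-15-oate | C=C1CC[C@@H]2[C@](C)(CO)CCC[C@@]2(C)[C@@H]1CC/C(CO)=C/C(=O)[O-].[Na+]
F8 | step 6 | (13Z)-ent-15-(tert-butyldiphenylsilyloxy)labda-8(17),13-diene-16,19-diol | C=C1CC[C@@H]2[C@](C)(CO)CCC[C@@]2(C)[C@@H]1CC/C(CO)=C/CO[Si](c1ccccc1)(c1ccccc1)C(C)(C)C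
F9 | step 6 | (13Z)-ent-16-acetoxy-15-(tert-butyldiphenylsilyloxy)labda-8(17),13-dien-19-ol | C=C1CC[C@@H]2[C@](C)(CO)CCC[C@@]2(C)[C@@H]1CC/C(COC(C)=O)=C/CO[Si](c1ccccc1)(c1ccccc1)C(C)(C)C
F10 | step 6 | (13Z)-ent-16-acetoxylabda-8(17),13-diene-15,19-diol | C=C1CC[C@@H]2[C@](C)(CO)CCC[C@@]2(C)[C@@H]1CC/C(COC(C)=O)=C/CO
F11 | step 6 | (13Z)-ent-16-acetoxy-19-hydroxylabda-8(17),13-dien-15-al | C=C1CC[C@@H]2[C@](C)(CO)CCC[C@@]2(C)[C@@H]1CC/C(COC(C)=O)=C/C=O
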